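The route rests on cutting the diene single bond between C4, the alkene CH remote from the carbinol, and C3, the carbon bearing the exocyclic methylidene, of the nine-carbon carbamate chain on thiazole C2 (C1 = NCH2). The (4Z)-CH=CH unit between the C7 carbinol and C3 is read as a latent alkyne, and C3 as the Markovnikov carbon of a second terminal alkyne. A Sonogashira sp–sp2 coupling joins the complete, unprotected thiazole homopropargylic alcohol to a 2-iodoalkene carbamate and gives a conjugated enyne that holds every carbon of the target. A conjugation-selective syn semi-reduction then sets the Z-alkene without touching the skipped diene at thiazole C4.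

Key step: step 9

Assumption (chemistry): (R)-TRIP is taken to direct the allenyl boronate to the Re face of aldehyde 10, the sense expected from its behaviour with simpler aldehydes; if the carbinol proved to be (S), the (S)-acid would be used with no other change.

Step 1
Reactants: 1 ethyl 2-cyano-2-methylpropanoate
Product: 2 ethyl 3-amino-2,2-dimethyl-3-sulfanylidenepropanoate
Conditions: (NH4)2S (20% aq.), MeOH, rt to 50 °C
Reagents that add atoms: ammonium sulfide, [NH4+].[NH4+].[S-2]
Why: Thionation of a nitrile, in which hydrosulfide adds to the ester-activated, non-enolisable nitrile and should give the primary thioamide needed for the thiazole ring synthesis.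

Step 2
Reactants: 2 ethyl 3-amino-2,2-dimethyl-3-sulfanylidenepropanoate; 3 1,3-dichloropropan-2-one
Product: 5 ethyl 2-[4-(chloromethyl)-1,3-thiazol-2-yl]-2-methylpropanoate, via hydroxythiazoline 4 (not isolated)
Conditions: acetone, MgSO4, reflux
Reagents that add atoms: none
Why: Hantzsch thiazole synthesis, in which S-alkylation by one CH2Cl group and attack of nitrogen on the ketone give the 4-hydroxythiazoline, whose dehydration aromatises the ring and leaves the second CH2Cl group at C4 as the handle for the side chain, the symmetry of 3 excluding regioisomers.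

Step 3
Reactants: 5 ethyl 2-[4-(chloromethyl)-1,3-thiazol-2-yl]-2-methylpropanoate; 6 pent-1-en-4-yne
Product: 7 ethyl 2-[4-(hex-5-en-2-yn-1-yl)-1,3-thiazol-2-yl]-2-methylpropanoate
Conditions: CuI (20 mol %), NaI (20 mol %), Cs2CO3, MeCN, 40 °C
Reagents that add atoms: none
Why: Copper-catalysed sp–sp3 alkynylation of the kind used for skipped enynes and diynes, in which the copper acetylide of 6 displaces the activated thiazol-4-ylmethyl halide (iodide formed in situ) under a carbonate base mild enough to spare the ester.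

Step 4
Reactants: 7 ethyl 2-[4-(hex-5-en-2-yn-1-yl)-1,3-thiazol-2-yl]-2-methylpropanoate
Product: 8 ethyl 2-{4-[(2Z)-hexa-2,5-dien-1-yl]-1,3-thiazol-2-yl}-2-methylpropanoate
Conditions: H2 (1 atm), Lindlar catalyst, quinoline, EtOAc, rt, stopped after 1 equiv H2
Reagents that add atoms: none
Why: Lindlar semi-hydrogenation, in which syn delivery of hydrogen on lead-poisoned palladium should give the (2Z)-alkene because the alkyne binds far more strongly than the terminal alkene or the product.

Step 5
Reactants: 8 ethyl 2-{4-[(2Z)-hexa-2,5-dien-1-yl]-1,3-thiazol-2-yl}-2-methylpropanoate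
Product: 10 2-{4-[(2Z)-hexa-2,5-dien-1-yl]-1,3-thiazol-2-yl}-2-methylpropanal, via aluminium hemiacetal 9 (not isolated)
Conditions: DIBAL-H (1.1 equiv), CH2Cl2, −78 °C; aq. Rochelle salt
Reagents that add atoms: none
Why: Partial reduction of an ester with DIBAL-H, in which the tetrahedral aluminium hemiacetal of the hindered α,α-dimethyl ester should persist at −78 °C and release the non-enolisable aldehyde only on work-up.

Step 6
Reactants: 10 2-{4-[(2Z)-hexa-2,5-dien-1-yl]-1,3-thiazol-2-yl}-2-methylpropanal; 11 4,4,5,5-tetramethyl-2-(propa-1,2-dien-1-yl)-1,3,2-dioxaborolane (allenylboronic acid pinacol ester)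
Product: 13 (3R)-2-{4-[(2Z)-hexa-2,5-dien-1-yl]-1,3-thiazol-2-yl}-2-methylhex-5-yn-3-ol, via pinacol borate 12 (not isolated)
Conditions: (R)-TRIP (20 mol %), 4 Å MS, toluene, 0 °C; aq. NaHCO3 work-up
Reagents that add atoms: none
Why: Chiral phosphoric acid-catalysed allenylboration (asymmetric carbonyl propargylation), in which the allenyl boronate adds through its γ-carbon in a closed six-membered transition state organised by the acid, which should direct attack to the Re face of the aldehyde and so set the (R)-carbinol with the terminal alkyne already in place.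

Step 7
Reactants: 14 but-3-yn-1-amine
Product: 15 methyl N-(but-3-yn-1-yl)carbamate
Conditions: ClCO2Me, Et3N, CH2Cl2, 0 °C
Reagents that add atoms: methyl chloroformate, COC(=O)Cl
Why: N-acylation of a primary amine with a chloroformate should give the methyl carbamate of the target without affecting the alkyne.

Step 8
Reactants: 15 methyl N-(but-3-yn-1-yl)carbamate
Product: 16 methyl N-(3-iodobut-3-en-1-yl)carbamate
Conditions: TMSCl, NaI, H2O (0.5 equiv), MeCN, rt, dark
Reagents that add atoms: sodium iodide, [Na+].[I-]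
Why: Markovnikov hydroiodination of a terminal alkyne, in which HI generated in situ should add with iodine on the internal carbon to give the 2-iodo-1-alkene, the carbamate being stable to these conditions at room temperature.

Step 9
Reactants: 13 (3R)-2-{4-[(2Z)-hexa-2,5-dien-1-yl]-1,3-thiazol-2-yl}-2-methylhex-5-yn-3-ol; 16 methyl N-(3-iodobut-3-en-1-yl)carbamate
Product: 17 methyl N-[(7R)-8-{4-[(2Z)-hexa-2,5-dien-1-yl]-1,3-thiazol-2-yl}-7-hydroxy-8-methyl-3-methylidenenon-4-yn-1-yl]carbamate
Conditions: Pd(PPh3)4 (5 mol %), CuI (10 mol %), Et3N, THF (degassed), rt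
Reagents that add atoms: none
Why: Pd(0) inserts into the C(sp2)–I bond of 16, the copper acetylide formed from the only terminal alkyne C–H of 13 transmetalates, and reductive elimination forms the C4–C3 bond as a C(sp)–C(sp2) bond. The closest known reaction type is the Sonogashira coupling of 2-halo-1-alkenes with functionalised terminal alkynes, which runs at room temperature in the presence of free hydroxyl and carbamate N–H groups. No ring is closed and no stereocentre is created: the C7 carbinol is remote from the reacting carbons and is not epimerisable under amine base, and the geometry of the C4=C5 alkene is left open until step 10. The step needs chemoselectivity (one C–I bond and one C(sp)–H bond, with the thiazole C5–H, the skipped diene and the methylidene inert to Pd(0)/Cu(I) at room temperature) and cross-coupling over alkyne homo-coupling, which exclusion of oxygen and a small excess of 16 should secure. Regiochemistry at C3 cannot drift because the iodine of 16 already sits on the carbon that must carry the methylidene, and a 1,1-disubstituted vinyl iodide has no alkene geometry to lose.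

Step 10
Reactants: 17 methyl N-[(7R)-8-{4-[(2Z)-hexa-2,5-dien-1-yl]-1,3-thiazol-2-yl}-7-hydroxy-8-methyl-3-methylidenenon-4-yn-1-yl]carbamate
Product: 18 methyl N-[(4Z,7R)-8-{4-[(2Z)-hexa-2,5-dien-1-yl]-1,3-thiazol-2-yl}-7-hydroxy-8-methyl-3-methylidenenon-4-en-1-yl]carbamate (mycothiazole)
Conditions: Zn(Cu/Ag), MeOH/H2O (1:1), rt to 40 °C
Reagents that add atoms: none
Why: Boland reduction, in which activated zinc transfers two electrons and two protons syn across the triple bond that is activated by conjugation with the C3 methylidene, so that the (4Z)-alkene should form while the isolated alkenes, the thiazole and the product diene are not reduced.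

Compound list
1 | ethyl 2-cyano-2-methylpropanoate | CCOC(=O)C(C)(C)C#N | starting material
2 | ethyl 3-amino-2,2-dimethyl-3-sulfanylidenepropanoate | CCOC(=O)C(C)(C)C(N)=S | intermediate
3 | 1,3-dichloropropan-2-one | ClCC(=O)CCl | starting material
4 | ethyl 2-[4-(chloromethyl)-4-hydroxy-4,5-dihydro-1,3-thiazol-2-yl]-2-methylpropanoate (racemic hydroxythiazoline) | CCOC(=O)C(C)(C)C1=NC(O)(CCl)CS1 | intermediate
5 | ethyl 2-[4-(chloromethyl)-1,3-thiazol-2-yl]-2-methylpropanoate | CCOC(=O)C(C)(C)c1nc(CCl)cs1 | intermediate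
6 | pent-1-en-4-yne | C=CCC#C | starting material
7 | ethyl 2-[4-(hex-5-en-2-yn-1-yl)-1,3-thiazol-2-yl]-2-methylpropanoate | CCOC(=O)C(C)(C)c1nc(CC#CCC=C)cs1 | intermediate
8 | ethyl 2-{4-[(2Z)-hexa-2,5-dien-1-yl]-1,3-thiazol-2-yl}-2-methylpropanoate | CCOC(=O)C(C)(C)c1nc(C/C=C\CC=C)cs1 | intermediate
9 | diisobutylaluminium hemiacetal of ester 8 (1-ethoxy-2-{4-[(2Z)-hexa-2,5-dien-1-yl]-1,3-thiazol-2-yl}-2-methylpropyl diisobutylaluminium oxide) | CCOC(O[Al](CC(C)C)CC(C)C)C(C)(C)c1nc(C/C=C\CC=C)cs1 | intermediate
10 | 2-{4-[(2Z)-hexa-2,5-dien-1-yl]-1,3-thiazol-2-yl}-2-methylpropanal | O=CC(C)(C)c1nc(C/C=C\CC=C)cs1 | intermediate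
11 | 4,4,5,5-tetramethyl-2-(propa-1,2-dien-1-yl)-1,3,2-dioxaborolane | C=C=CB1OC(C)(C)C(C)(C)O1 | starting material
12 | pinacol borate of alcohol 13 (2-{[(3R)-2-{4-[(2Z)-hexa-2,5-dien-1-yl]-1,3-thiazol-2-yl}-2-methylhex-5-yn-3-yl]oxy}-4,4,5,5-tetramethyl-1,3,2-dioxaborolane) | C=CC/C=C\Cc1csc(C(C)(C)[C@H](OB2OC(C)(C)C(C)(C)O2)CC#C)n1 | intermediate
13 | (3R)-2-{4-[(2Z)-hexa-2,5-dien-1-yl]-1,3-thiazol-2-yl}-2-methylhex-5-yn-3-ol | C=CC/C=C\Cc1csc(C(C)(C)[C@H](O)CC#C)n1 | intermediate
14 | but-3-yn-1-amine | C#CCCN | starting material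
15 | methyl N-(but-3-yn-1-yl)carbamate | C#CCCNC(=O)OC | intermediate
16 | methyl N-(3-iodobut-3-en-1-yl)carbamate | C=C(I)CCNC(=O)OC | intermediate
17 | methyl N-[(7R)-8-{4-[(2Z)-hexa-2,5-dien-1-yl]-1,3-thiazol-2-yl}-7-hydroxy-8-methyl-3-methylidenenon-4-yn-1-yl]carbamate | C=CC/C=C\Cc1csc(C(C)(C)[C@H](O)CC#CC(=C)CCNC(=O)OC)n1 | intermediate
18 | methyl N-[(4Z,7R)-8-{4-[(2Z)-hexa-2,5-dien-1-yl]-1,3-thiazol-2-yl}-7-hydroxy-8-methyl-3-methylidenenon-4-en-1-yl]carbamate (mycothiazole) | C=CC/C=C\Cc1csc(C(C)(C)[C@H](O)C/C=C\C(=C)CCNC(=O)OC)n1 | target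

Total step count: 10. Longest linear sequence: 8 steps (steps 1–6, 9 and 10); steps 7 and 8 form the short second branch.

Steps most likely to fail

1. Step 6. The neopentyl-type aldehyde is hindered and the basic thiazole nitrogen may bind the acid catalyst, so the catalysed pathway may be slow, the uncatalysed allenylboration may compete and the facial selectivity may be poor. Fallback, setting out from 10 and returning at 13: methylene transfer with trimethylsulfonium iodide and KHMDS (Corey–Chaykovsky epoxidation of the non-enolisable aldehyde) should give racemic 2-(2-{4-[(2Z)-hexa-2,5-dien-1-yl]-1,3-thiazol-2-yl}propan-2-yl)oxirane F1. Hydrolytic kinetic resolution with (S,S)-(salen)Co(III)OAc and 0.55 equiv of water should consume the (R)-epoxide and leave (2S)-2-(2-{4-[(2Z)-hexa-2,5-dien-1-yl]-1,3-thiazol-2-yl}propan-2-yl)oxirane F2. BF3·OEt2-promoted opening at the unhindered CH2 terminus with lithium (trimethylsilyl)acetylide at −78 °C should give (3R)-2-{4-[(2Z)-hexa-2,5-dien-1-yl]-1,3-thiazol-2-yl}-2-methyl-6-(trimethylsilyl)hex-5-yn-3-ol F3, the descriptor changing from S to R only through the priority switch. K2CO3 in MeOH then removes the silyl group to give 13.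

2. Step 3. The doubly activated CH2 groups of 6 and of the product may undergo base-mediated propargyl-to-allene isomerisation, the displacement may be slow, and the semi-hydrogenation that follows adds the risk of reducing the terminal alkene. Fallback, setting out from 2 and returning at 8 (it bypasses 5 and 7): Hantzsch condensation of 2 with ethyl 4-chloro-3-oxobutanoate should give ethyl 2-[4-(2-ethoxy-2-oxoethyl)-1,3-thiazol-2-yl]-2-methylpropanoate F4. One equivalent of DIBAL-H at −78 °C should reduce only the unhindered acetate ester to ethyl 2-methyl-2-[4-(2-oxoethyl)-1,3-thiazol-2-yl]propanoate F5, which is used crude. A salt-free Z-selective Wittig reaction with the ylide from but-3-en-1-yl(triphenyl)phosphonium bromide and NaHMDS (THF, −78 °C) should then give 8 with no hydrogenation step.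

3. Step 10. Conversion on the heterogeneous metal may stop early, or Z-selectivity may erode and the conjugated system may be over-reduced. Fallback, setting out from 13 and returning at 18 (it bypasses 17): silylation of the carbinol with 1,1,3,3-tetramethyldisilazane should give {[(3R)-2-{4-[(2Z)-hexa-2,5-dien-1-yl]-1,3-thiazol-2-yl}-2-methylhex-5-yn-3-yl]oxy}dimethylsilane F6. Intramolecular endo-dig trans-hydrosilylation with [Cp*Ru(MeCN)3]PF6 in CH2Cl2 should close the six-membered cyclic (Z)-alkenylsiloxane (6R)-6-(2-{4-[(2Z)-hexa-2,5-dien-1-yl]-1,3-thiazol-2-yl}propan-2-yl)-2,2-dimethyl-3,6-dihydro-2H-1,2-oxasiline F7, in which the ring fixes the cis geometry. Fluoride-promoted Hiyama–Denmark coupling of F7 with iodide 16 (TBAF, Pd2(dba)3, THF, rt) should form the same C4–C3 bond with retention and release the free carbinol, giving 18 directly.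

Further compounds
F1 | step 6 | racemic 2-(2-{4-[(2Z)-hexa-2,5-dien-1-yl]-1,3-thiazol-2-yl}propan-2-yl)oxirane | C=CC/C=C\Cc1csc(C(C)(C)C2CO2)n1
F2 | step 6 | (2S)-2-(2-{4-[(2Z)-hexa-2,5-dien-1-yl]-1,3-thiazol-2-yl}propan-2-yl)oxirane | C=CC/C=C\Cc1csc(C(C)(C)[C@H]2CO2)n1
F3 | step 6 | (3R)-2-{4-[(2Z)-hexa-2,5-dien-1-yl]-1,3-thiazol-2-yl}-2-methyl-6-(trimethylsilyl)hex-5-yn-3-ol | C=CC/C=C\Cc1csc(C(C)(C)[C@H](O)CC#C[Si](C)(C)C)n1
F4 | step 3 | ethyl 2-[4-(2-ethoxy-2-oxoethyl)-1,3-thiazol-2-yl]-2-methylpropanoate | CCOC(=O)Cc1csc(C(C)(C)C(=O)OCC)n1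
F5 | step 3 | ethyl 2-methyl-2-[4-(2-oxoethyl)-1,3-thiazol-2-yl]propanoate | CCOC(=O)C(C)(C)c1nc(CC=O)cs1
F6 | step 10 | {[(3R)-2-{4-[(2Z)-hexa-2,5-dien-1-yl]-1,3-thiazol-2-yl}-2-methylhex-5-yn-3-yl]oxy}dimethylsilane | C=CC/C=C\Cc1csc(C(C)(C)[C@H](O[SiH](C)C)CC#C)n1
F7 | step 10 | (6R)-6-(2-{4-[(2Z)-hexa-2,5-dien-1-yl]-1,3-thiazol-2-yl}propan-2-yl)-2,2-dimethyl-3,6-dihydro-2H-1,2-oxasiline | C=CC/C=C\Cc1csc(C(C)(C)[C@H]2CC=C[Si](C)(C)O2)n1
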